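The constants were set for the occasion; the rest is arithmetic.

At 50 s I read target, so the question is how many growth times fit into that time.

| setting | winter | noon | summer |
|---|---|---|---|
| substrate | 0.050 M | 0.050 M | 0.050 M |
| time | 50 s |  | 50 s |
| remark | plug flow through a tube for 50 s, no back-mixing | a single well-mixed tank run continuously and read at steady state, 50 s in it on average | everything together in a closed stirred flask, run for 50 s |

- the set-up with the highest amount of target at the outlet or at the end, in percent of the substrate put in ("none" if the first two lie within 2 percentage points) (winter / noon / summer / none)
- amount of target at the outlet or at the end, in percent of the substrate put in, winter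
- amount of target at the outlet or at the end, in percent of the substrate put in, noon
- amount of target at the outlet or at the end, in percent of the substrate put in, summer

    substrate + target → 2 target (k1 = 1.00 L mol⁻¹ s⁻¹)
    substrate → target (k2 = 1.27 × 10⁻⁴ s⁻¹)
    substrate ⇌ dormant form (K3 = 0.62, k3 = 0.00822 s⁻¹)
    target ⇌ isomer of the product (K4 = 2.1, k4 = 0.00216 s⁻¹)
    substrate → decomposition product (k5 = 2.04 × 10⁻⁵ s⁻¹)

Target makes more target with constant 1.00 L mol⁻¹ s⁻¹, which is autocatalysis, so at the charge of 0.050 M it grows e-fold every 20.0 s, shorter than the 50 s on hand. These are my two times. The forward half-life of target into its isomer, 5.3 min, is longer than the run. The direct step from substrate, with half-life 91 min, is far slower than the run, so it serves as a seed, worth 0.254% of the charge in k2/k1.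

Substrate sags towards the dormant form with relaxation half-life 32.3 s, and I replace that curve by its mean over the run, 85.2% of the charge. Growth is then pseudo-first-order in target. The gain, constant k1 times mean substrate times time, is 2.13.

The winter tube is a closed flask with time laid along it, so winter and summer match. Each gives the seed times (e^gain − 1), which is 1.88%. The noon tank washes target out, so for target to hold there at steady state I estimate a gain of about one, taking the time as the average stay, which puts its substrate near 1/(k1 t), or 0.0200 M. That leaves 60.0% of the charge to share among target, dormant form, isomer and decomposition product, so I commit to noon by a wide margin.

The forecast says “Plug flow and the closed flask are kinetically identical here”. It gives 1.7% for winter, 1.7% for summer and 41.1% for noon, so it picks noon; my batch figure of 1.88% runs higher than its 1.7%.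

The simulation gives 1.72% in winter, 1.72% in summer and 41.1% at noon, so noon leads.

The noon tank holds 0.0219 M of substrate, a gain of 1.09, against 2.13 in the summer flask. Read at 2.0 min, that summer flask has by my reckoning a relaxation mean of 75.4%, so its gain comes to 4.53. The seed rule then gives 23.3%, and the flask holds 15.0%.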